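**Retrosynthetic overview**
1. The target comes from hydrogenation (C5=C6 and C12=C13) of a Z-oxonenone. That ring is closed last by RCM between the C3-allyl group and a C9-(2-oxobut-3-enyl) group.
2. The C8–C9 bond comes from convex-face C-glycosidation of a lactol acetate derived from a tricyclic γ-lactone. The C11-OAc comes from convex-face 1,2-reduction of the ring-A enone.
3. Key step: the oxepane and the γ-lactone (the future THF) form in one acid-catalysed cascade. O16 opens the C2–C3 epoxide at tertiary C3 with inversion, and the freed O2 lactonises onto the C9 ester.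
4. Ring A comes from a formal [3+3] annulation. An alkylidene β-keto ester (epoxy aldehyde + methyl 3-oxopentanoate) takes up a β-methyl aldehyde by Michael addition, then aldol condensation closes the ring.
5. Ring order: cyclohexenone, then oxepane + lactone together, then oxonane. Stereo sources: Sharpless epoxide (C2, C3), bromo alcohol (C15), organocatalyst (C1, C14), substrate control (C9–C12).

Assumption: atoms are named by asbestinin numbering (ring A = C1, C10–C14; THF = C1, C2, O, C9, C10; oxepane = C1–C3, O, C16, C15, C14). The labile C10 of β-keto esters 14–16 and the E/Z geometry of 13 are left undefined.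

Step 1
Reactants: 1 but-2-yn-1-ol
Product: 3 (Z)-3-iodobut-2-en-1-ol, via cyclic vinylalanate 2 (not isolated)
Conditions: Red-Al, THF, 0 °C to rt; then I2, −78 °C
Reagents that add atoms: iodine, II
Why: Hydroxyl-directed trans-hydroalumination of the propargylic alcohol places Al on C3 in a five-membered alanate, and iodinolysis with retention gives only the Z-iodide (I cis to CH2OH).

Step 2
Reactants: 3 (Z)-3-iodobut-2-en-1-ol; 4 allyltributylstannane
Product: 5 (Z)-3-methylhexa-2,5-dien-1-ol
Conditions: Pd2(dba)3 (2.5 mol %), AsPh3, CuI, DMF, rt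
Reagents that add atoms: none
Why: Stille cross-coupling keeps the olefin geometry, so the allyl group ends cis to CH2OH (nerol-type Z-olefin), which the later inversion at C3 requires.

Step 3
Reactants: 5 (Z)-3-methylhexa-2,5-dien-1-ol
Product: 6 [(2S,3R)-3-allyl-3-methyloxiran-2-yl]methanol
Conditions: Ti(OiPr)4 (10 mol %), L-(+)-DET (12 mol %), t-BuOOH, 4 Å MS, CH2Cl2, −20 °C
Reagents that add atoms: tert-butyl hydroperoxide, CC(C)(C)OO
Why: Katsuki–Sharpless asymmetric epoxidation touches only the allylic-alcohol olefin, and as with nerol the L-(+)-tartrate gives the (2S,3R)-epoxide, fixing C2 directly and C3 through its later inversion.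

Step 4
Reactants: 6 [(2S,3R)-3-allyl-3-methyloxiran-2-yl]methanol
Product: 7 (2R,3R)-3-allyl-3-methyloxirane-2-carbaldehyde (same spatial arrangement as 6)
Conditions: TEMPO (10 mol %), PhI(OAc)2, CH2Cl2, rt
Reagents that add atoms: none
Why: The TEMPO/oxoammonium oxidation stops at the aldehyde under near-neutral conditions, so the epoxide, the terminal olefin and the poorly enolisable α-centre are untouched.

Step 5
Reactants: 8 (S)-3-bromo-2-methylpropan-1-ol
Product: 9 (S)-(3-bromo-2-methylpropoxy)triethylsilane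
Conditions: Et3SiCl, imidazole, CH2Cl2, 0 °C
Reagents that add atoms: chlorotriethylsilane, CC[Si](Cl)(CC)CC
Why: Silylation masks O16 so that it cannot add to the ring-A enone (5-exo oxa-Michael) later, and the C15 stereocentre is not involved.

Step 6
Reactants: 9 (S)-(3-bromo-2-methylpropoxy)triethylsilane
Product: 11 (R)-3-methyl-4-(triethylsilyloxy)butanal, via Grignard reagent 10 (not isolated)
Conditions: Mg, THF, 40 °C; then DMF, 0 °C; aq. NH4Cl
Reagents that add atoms: N,N-dimethylformamide, CN(C)C=O
Why: Bouveault formylation of the primary Grignard reagent adds C13 without touching C15 (the descriptor changes only through CIP priorities).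

Step 7
Reactants: 7 (2R,3R)-3-allyl-3-methyloxirane-2-carbaldehyde; 12 methyl 3-oxopentanoate
Product: 13 methyl 2-{[(2S,3R)-3-allyl-3-methyloxiran-2-yl]methylidene}-3-oxopentanoate (E/Z mixture)
Conditions: piperidine (10 mol %), AcOH (10 mol %), 4 Å MS, CH2Cl2, 0 °C
Reagents that add atoms: none
Why: Knoevenagel condensation of the reactive, poorly enolisable epoxy aldehyde with the active methylene (C10) gives the doubly activated C1=C10 acceptor under buffered conditions that leave the trisubstituted epoxide intact.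

Step 8
Reactants: 13 methyl 2-{[(2S,3R)-3-allyl-3-methyloxiran-2-yl]methylidene}-3-oxopentanoate; 11 (R)-3-methyl-4-(triethylsilyloxy)butanal
Product: 15 methyl (5S,6S)-6-[(2S,3R)-3-allyl-3-methyloxiran-2-yl]-3-methyl-2-oxo-5-[(R)-1-(triethylsilyloxy)propan-2-yl]cyclohex-3-ene-1-carboxylate, via Michael adduct 14 (not isolated)
Conditions: (R)-2-[diphenyl(trimethylsilyloxy)methyl]pyrrolidine (20 mol %), PhCO2H (20 mol %), toluene, 0 °C to rt; then pyrrolidine (30 mol %), AcOH (60 mol %), 4 Å MS, 45 °C
Reagents that add atoms: none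
Why: A syn-selective enamine Michael addition (C14 to C1) followed by an amine/acid-mediated intramolecular aldol (Mannich-type) condensation of C12 onto the C13 aldehyde amounts to a formal [3+3] Robinson-type annulation, in which the (R)-catalyst sets 14S and 1S (syn adduct = 5,6-trans) and the epimerisable C14 can also settle into the trans-diequatorial arrangement.

Step 9
Reactants: 15 epoxy enone β-keto ester (as named in step 8)
Product: 17 tricyclic keto-lactone (ring-A 12-en-11-one, C9(=O)–O–C2 γ-lactone cis-fused at C1/C10, C3–O–C16 oxepane trans-fused at C1/C14, C3 bearing Me and allyl), via oxepane silyl ether 16 (not isolated)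
Conditions: Tf2NH (10 mol %), CH2Cl2 (5 mM), −78 °C to rt
Reagents that add atoms: none
Why: Proposed new method: H+ (then Et3Si+ as chain carrier) activates the epoxide, whose C3–O bond is the weaker one (tertiary cationic character, while C2 is shielded by quaternary C3 and branched C1), so the silyl-ether oxygen O16 attacks C3 in 7-endo fashion with inversion to give 3S, passes its silyl group to O2 (16), and O2 then lactonises onto the cis C9 ester (C10 equilibrates) with loss of Et3SiOMe, forming the oxepane and the lactone in one operation; the closest known reaction types are acid-promoted endo-selective hydroxy-epoxide cyclisation at the tertiary carbon (oxepane-forming polyepoxide cascades) and silyl-triflate activation of epoxy silyl ethers.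

Step 10
Reactants: 17 tricyclic keto-lactone
Product: 18 tricyclic 11-hydroxy lactone (allylic alcohol, C11 configured as in the target)
Conditions: NaBH4, CeCl3·7H2O, MeOH, −40 °C
Reagents that add atoms: none
Why: Luche 1,2-reduction delivers hydride to the convex face (syn to H1/H10, anti to the lactone ring), placing O11 cis to the C10–C9 bond and ending the lability of C10.

Step 11
Reactants: 18 tricyclic 11-hydroxy lactone
Product: 20 C11,C9-diacetate (allylic acetate plus anomeric acetate, C9 epimers), via lactol 19 (not isolated)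
Conditions: DIBAL-H (3.2 equiv), CH2Cl2, −78 °C; then pyridine, DMAP, Ac2O, −78 to 0 °C
Reagents that add atoms: acetic anhydride, CC(=O)OC(C)=O
Why: Reductive acetylation of the lactone (DIBAL-H, then trapping of the aluminium alkoxides with Ac2O) installs the final C11 acetate and the C9 leaving group in one flask without touching any stereocentre.

Step 12
Reactants: 20 C11,C9-diacetate; 21 2-(trimethylsilyloxy)buta-1,3-diene
Product: 22 C9-(2-oxobut-3-enyl) tricycle (vinyl ketone, C9 as in the target)
Conditions: TMSOTf (20 mol %), CH2Cl2, −78 °C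
Reagents that add atoms: none
Why: In this Mukaiyama-type C-glycosidation only the anomeric acetate ionises at −78 °C, and the enol silane attacks the oxocarbenium ion from the convex face (anti to C11 on C10), giving the 2,5-cis, 4,5-trans THF with C8 on the same face as C3.

Step 13
Reactants: 22 C9-(2-oxobut-3-enyl) tricycle
Product: 23 tetracyclic (5Z)-oxonen-7-one (11-acetoxy-5,12-diene)
Conditions: Hoveyda–Grubbs II (10 mol %), 1,4-benzoquinone (20 mol %), toluene (1 mM), 80 °C
Reagents that add atoms: none
Why: Ring-closing metathesis joins the C3-allyl and vinyl-ketone termini, both held on the convex face of the 2,5-cis THF, to give the Z-enone of the nine-membered ether, while the trisubstituted ring-A olefin stays inert.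

Step 14
Reactants: 23 tetracyclic (5Z)-oxonen-7-one
Product: 24 target, CNP0288436.2
Conditions: H2 (4 atm), 5 % Rh/Al2O3, EtOAc, rt
Reagents that add atoms: none
Why: Heterogeneous hydrogenation saturates the enone olefin and adds H2 to C12=C13 from the open convex face (the axial C10–C9 bond blocks the other), placing the C12 methyl cis to OAc, and Rh is chosen over Pd to avoid allylic C–O hydrogenolysis.

**Compound list**
1 | but-2-yn-1-ol | CC#CCO | starting material
2 | sodium cyclic (Z)-vinylalanate from 1 and Red-Al | CC1=CCO[Al-]1(OCCOC)OCCOC.[Na+] | intermediate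
3 | (Z)-3-iodobut-2-en-1-ol | C/C(I)=C/CO | intermediate
4 | allyltributylstannane | C=CC[Sn](CCCC)(CCCC)CCCC | starting material
5 | (Z)-3-methylhexa-2,5-dien-1-ol | C/C(CC=C)=C/CO | intermediate
6 | [(2S,3R)-3-allyl-3-methyloxiran-2-yl]methanol | OC[C@@H]1O[C@]1(C)CC=C | intermediate
7 | (2R,3R)-3-allyl-3-methyloxirane-2-carbaldehyde | O=C[C@@H]1O[C@]1(C)CC=C | intermediate
8 | (S)-3-bromo-2-methylpropan-1-ol | BrC[C@@H](C)CO | starting material
9 | (S)-(3-bromo-2-methylpropoxy)triethylsilane | BrC[C@@H](C)CO[Si](CC)(CC)CC | intermediate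
10 | [2-methyl-3-(triethylsilyloxy)propyl]magnesium bromide | Br[Mg]C[C@@H](C)CO[Si](CC)(CC)CC | intermediate
11 | (R)-3-methyl-4-(triethylsilyloxy)butanal | O=CC[C@@H](C)CO[Si](CC)(CC)CC | intermediate
12 | methyl 3-oxopentanoate | CCC(=O)CC(=O)OC | starting material
13 | methyl 2-{[(2S,3R)-3-allyl-3-methyloxiran-2-yl]methylidene}-3-oxopentanoate (E/Z) | COC(=O)C(=C[C@@H]1O[C@]1(C)CC=C)C(=O)CC | intermediate
14 | methyl (3S,4S,5R)-3-[(2S,3R)-3-allyl-3-methyloxiran-2-yl]-4-formyl-5-methyl-2-propanoyl-6-(triethylsilyloxy)hexanoate | COC(=O)C(C(=O)CC)[C@@H]([C@@H]1O[C@]1(C)CC=C)[C@@H](C=O)[C@@H](C)CO[Si](CC)(CC)CC | intermediate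
15 | methyl (5S,6S)-6-[(2S,3R)-3-allyl-3-methyloxiran-2-yl]-3-methyl-2-oxo-5-[(R)-1-(triethylsilyloxy)propan-2-yl]cyclohex-3-ene-1-carboxylate | COC(=O)C1C(=O)C(C)=C[C@@H]([C@@H](C)CO[Si](CC)(CC)CC)[C@@H]1[C@@H]2O[C@]2(C)CC=C | intermediate
16 | ring-A/oxepane bicycle: methyl keto ester with C3–O–C16 ether (3S), C2–OSiEt3, C3-allyl | COC(=O)C1C(=O)C(C)=C[C@H]2[C@@H](C)CO[C@@](C)(CC=C)[C@@H](O[Si](CC)(CC)CC)[C@H]12 | intermediate
17 | tricyclic keto-lactone (12-en-11-one, C9 γ-lactone, oxepane; all centres as in the target) | O=C1[C@@H]2[C@@H]3[C@@H](C=C1C)[C@@H](C)CO[C@@](C)(CC=C)[C@H]3OC2=O | intermediate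
18 | tricyclic 11-hydroxy lactone | O[C@H]1[C@@H]2[C@@H]3[C@@H](C=C1C)[C@@H](C)CO[C@@](C)(CC=C)[C@H]3OC2=O | intermediate
19 | 11-hydroxy C9-lactol (formed as its aluminium alkoxide) | O[C@H]1[C@@H]2[C@@H]3[C@@H](C=C1C)[C@@H](C)CO[C@@](C)(CC=C)[C@H]3OC2O | intermediate
20 | C11,C9-diacetate (C9 epimers) | CC(=O)O[C@H]1[C@@H]2[C@@H]3[C@@H](C=C1C)[C@@H](C)CO[C@@](C)(CC=C)[C@H]3OC2OC(C)=O | intermediate
21 | 2-(trimethylsilyloxy)buta-1,3-diene | C=CC(=C)O[Si](C)(C)C | starting material
22 | C9-(2-oxobut-3-enyl), C3-allyl tricycle | CC(=O)O[C@H]1[C@@H]2[C@@H]3[C@@H](C=C1C)[C@@H](C)CO[C@@](C)(CC=C)[C@H]3O[C@H]2CC(=O)C=C | intermediate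
23 | tetracyclic (5Z)-oxonen-7-one, 12,13-ene | CC(=O)O[C@H]1[C@@H]2[C@@H]3[C@@H](C=C1C)[C@@H](C)CO[C@@]1(C)C/C=C\C(=O)C[C@@H]2O[C@@H]31 | intermediate
24 | CNP0288436.2 (1S,2S,3S,9S,10R,11R,12R,14S,15R) | CC(=O)O[C@H]1[C@@H]2[C@@H]3[C@@H](C[C@H]1C)[C@@H](C)CO[C@@]1(C)CCCC(=O)C[C@@H]2O[C@@H]31 | target

**Step count and risks**

Total steps: 14. Longest linear sequence: 12 (steps 1–4 and 7–14).

**Most likely to fail, first: step 9.**
- Risks: 6-exo attack at C2, a 1,2-hydride shift to a C2 ketone, or poor nucleophilicity of the silyl ether.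

**Second: step 8.**
- Risks: slow ring closure at the unactivated C12, or amine attack on the epoxide.
- The fallback sets out from 7, 11 and 12 and comes back at 15.
- Compound 12 is γ-phosphonylated (NaH, n-BuLi; ClP(OEt)2; H2O2) to methyl 4-(diethoxyphosphoryl)-3-oxopentanoate F1.
- F1 is condensed with 7 to the alkylidene keto phosphonate F2.
- Aldehyde 11 is added under the same enamine catalysis to give the phosphonate Michael adduct F3.
- Ring A is closed by an intramolecular Horner–Wadsworth–Emmons reaction (LiCl, i-Pr2NEt, MeCN, rt) to give 15.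

**Third: step 13.**
- Risk: a nine-membered enone may not close by RCM, with dimerisation instead.
- The fallback sets out from 20 and comes back at 23.
- The terminal olefin of 20 is cleaved (OsO4 cat., NaIO4, 2,6-lutidine) to the C5 aldehyde F4.
- Stork–Zhao olefination (Ph3PCH2I+ I−, NaHMDS) gives the (Z)-vinyl iodide F5.
- C-glycosidation with (vinyloxy)trimethylsilane and TMSOTf gives the C7 aldehyde F6.
- An intramolecular Nozaki–Hiyama–Kishi reaction (CrCl2, NiCl2 cat., DMSO, high dilution) closes the C6–C7 bond to the cyclic allylic alcohol F7.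
- Dess–Martin oxidation of F7 gives 23.

Further compounds
F1 | step 8 | methyl 4-(diethoxyphosphoryl)-3-oxopentanoate | CCOP(=O)(OCC)C(C)C(=O)CC(=O)OC
F2 | step 8 | alkylidene keto phosphonate (Knoevenagel adduct of F1 and 7) | CCOP(=O)(OCC)C(C)C(=O)C(=C[C@@H]1O[C@]1(C)CC=C)C(=O)OC
F3 | step 8 | phosphonate Michael adduct of F2 and 11 | CCOP(=O)(OCC)C(C)C(=O)C(C(=O)OC)[C@@H]([C@@H]1O[C@]1(C)CC=C)[C@@H](C=O)[C@@H](C)CO[Si](CC)(CC)CC
F4 | step 13 | C5 aldehyde diacetate | CC(=O)O[C@H]1[C@@H]2[C@@H]3[C@@H](C=C1C)[C@@H](C)CO[C@@](C)(CC=O)[C@H]3OC2OC(C)=O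
F5 | step 13 | (Z)-vinyl iodide diacetate | CC(=O)O[C@H]1[C@@H]2[C@@H]3[C@@H](C=C1C)[C@@H](C)CO[C@@](C)(C/C=C\I)[C@H]3OC2OC(C)=O
F6 | step 13 | C7 aldehyde (Z)-vinyl iodide | CC(=O)O[C@H]1[C@@H]2[C@@H]3[C@@H](C=C1C)[C@@H](C)CO[C@@](C)(C/C=C\I)[C@H]3O[C@H]2CC=O
F7 | step 13 | cyclic (5Z)-allylic C7 alcohol | CC(=O)O[C@H]1[C@@H]2[C@@H]3[C@@H](C=C1C)[C@@H](C)CO[C@@]1(C)C/C=C\C(O)C[C@@H]2O[C@@H]31
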